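The vessel is closed, stirred and isothermal, and I follow one quantity in it: v, the rate at which the chain eats starting material. Initiator splits into two initiating radicals, and each adds to starting material to give chain carrier. Chain carrier meets partner, giving product and an initiating radical again. Each radical also pairs off with its own kind, and partner decomposes by itself.

starting material 0.21 M; partner 0.210 M; initiator 18 mM; time 80 min
1. conversion of starting material at 80 min
2. amount of product at 80 min, in percent of the starting material charged
- in percentages every species weighs as the starting material in it: one ended chains B counts as two
- a doubled species enters its step squared and goes two at a time
- run time (flask): 80 min
    initiator → 2 initiating radical (k1 = 0.0089 /s)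
    starting material + initiating radical → chain carrier (k2 = 2200 /M/s)
    partner + chain carrier → product + initiating radical (k3 = 2500 /M/s)
    2 initiating radical → ended chains A (k4 = 9.7 × 10⁶ /M/s)
    2 chain carrier → ended chains B (k5 = 8.1 × 10⁶ /M/s)
    partner → decomposed reagent (k6 = 0.0077 /s)

I begin at the start. I let radicals pair off as fast as initiator splits (the steady-state approximation), and I let addition and transfer carry the same v, at pseudo-first-order frequencies of 462 /s and 525 /s. Solving this gives 87.8 mM/min.

Three losses slow v, each as a fraction of v. It follows the square root of initiator, which costs 0.267 /min. Partner's decay counts by the share of pairing done by chain carrier, 0.393 at the start and tending to 1 as partner falls. I join these ends at their middle, 0.696, which costs 0.322 /min. With equal charges, the chain's own consumption costs 0.418 /min, more than either other loss, but this loss shrinks with v.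

The fixed losses sum to 0.589 /min. I call the chain's reach the conversion at which v, so slowed, meets zero: the natural logarithm of one plus self-consumption over fixed loss, 53.7%. The fixed time of 1.70 min is far under 80 min, so I commit to the reach as the conversion asked. Product must lie below it by whatever pairs off into ended chains B.

The forecast gives 54.6% and 43.5%, holding that “80 min is effectively the end of reaction”. The flask gives a conversion of 54.8% and product of 43.6%.

The flask's conversion stands 1.1 percentage points above my reach. At 8.00 min this flask holds 45.4% of its starting material and 0.379% of its partner, and at 800 min starting material still stands at 45.2%. For a second flask charged with 0.031 M of initiator I reckon a starting v of 115 mM/min, so its self-consumption is 0.549 /min, its fixed loss is unchanged, and its reach is 65.8%; that flask reaches 68.4%.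

The numbers of this flask belong to no real substance.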